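**Retrosynthetic overview**

1. Core numbering used throughout: C1 (acyl bridgehead), C2–C3–C4 (enolised β-diketone), C5 (prenyl bridgehead), C6, C7 (prenyl), C8 (CMe2), C9 (bridging C=O). The last step opens a temporary pyran ring (C3–CH2–CH2–CMe2–O–C4), which reveals the tertiary alcohol and the vinylogous acid together; before that the C1 acyl group is added by bridgehead aldol addition and oxidation.
2. Key disconnection: C1–C2 and C4–C5, formed in one flask together with the pyran C–C and C–O bonds, by joining three components: a cyclohexanone methyl enol ether (ring C9–C1–C8–C7–C6–C5), malonyl dichloride (C2–C3–C4) and 3-methylbut-2-enal.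
3. Enabling feature: in the six-membered ring C9–C1–C8–C7–C6–C5 the C9 carbonyl lies between two enolisable α-carbons, C1 and C5. This latent 1,3-bis-nucleophile matches the 1,3-diacyl unit C2–C3–C4, and the C7 stereocentre steers the 1,3-diaxial bridge, so C5 epimers and enol-ether isomers converge.
4. The cyclohexanone comes from (S)-4-prenylcyclohex-2-enone (organocatalytic Michael/aldol annulation) by two copper-catalysed methyl additions and α′-prenylation.
5. Ring order: cyclohexane ring (step 2); second carbocycle of the bicyclo[3.3.1]nonane plus temporary pyran (step 7); pyran opened (step 12).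

Key step: step 7

Remark: the target is a vinylogous acid whose two enol tautomers interconvert, so the tautomer of the given SMILES is the one drawn; (R)-2-methylbutan-1-ol is taken as a purchasable single enantiomer.

**Route**

Step 1
Reactants: 1 2-methylbut-3-en-2-ol; 2 ethyl vinyl ether
Product: 4 5-methylhex-4-enal, via allyl vinyl ether 3 (not isolated)
Conditions: 2 (excess), Hg(OAc)2 (cat.), sealed tube, 130 °C
Reagents that add atoms: none
Why: Transetherification of the tertiary allylic alcohol followed by Claisen rearrangement of 3 through a chair transition state should give the γ,δ-unsaturated aldehyde; no stereocentre is formed.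

Step 2
Reactants: 4 5-methylhex-4-enal; 5 but-3-en-2-one
Product: 7 (4S)-4-(3-methylbut-2-en-1-yl)cyclohex-2-en-1-one, via keto aldehyde 6 (not isolated)
Conditions: (S)-2-[methoxy(diphenyl)methyl]pyrrolidine (5 mol %), ethyl 3,4-dihydroxybenzoate (20 mol %), neat, 4 °C; then LiOH (cat.), i-PrOH, rt
Reagents that add atoms: none
Why: Enamine-catalysed asymmetric Michael addition to the enone (the diarylmethyl group of the (S)-catalyst shields one face of the E-enamine, which should set the (S)-configured α-carbon of 6) followed by intramolecular aldol condensation closes the cyclohexenone, the stereocentre becoming C4 of 7 (C7 of the target).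

Step 3
Reactants: 7 (4S)-4-(3-methylbut-2-en-1-yl)cyclohex-2-en-1-one
Product: 9 (4S)-3-methyl-4-(3-methylbut-2-en-1-yl)cyclohex-2-en-1-one, via silyl enol ether 8 (not isolated)
Conditions: MeMgBr, CuBr·SMe2 (cat.), Me3SiCl, THF, −78 °C; then Pd(OAc)2 (cat.), O2 (1 atm), DMSO, 40 °C
Reagents that add atoms: methylmagnesium bromide, C[Mg]Br
Why: Copper-catalysed conjugate addition with silyl trapping gives the enol ether regiospecifically (methyl anti to the prenyl group, a centre that is erased again), and Saegusa oxidation restores the enone, now β-methylated; the existing stereocentre is not touched.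

Step 4
Reactants: 9 (4S)-3-methyl-4-(3-methylbut-2-en-1-yl)cyclohex-2-en-1-one
Product: 11 (4S)-3,3-dimethyl-4-(3-methylbut-2-en-1-yl)cyclohexan-1-one, via silyl enol ether 10 (not isolated)
Conditions: MeMgBr, CuBr·SMe2 (cat.), Me3SiCl, THF, −40 °C; then 1 M HCl
Reagents that add atoms: methylmagnesium bromide, C[Mg]Br
Why: A second silyl-chloride-accelerated copper-catalysed 1,4-addition to the β,β-disubstituted enone builds the gem-dimethyl carbon (C8) next to the stereocentre, which is unaffected; acid work-up cleaves the silyl enol ether.

Step 5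
Reactants: 11 (4S)-3,3-dimethyl-4-(3-methylbut-2-en-1-yl)cyclohexan-1-one; 12 1-bromo-3-methylbut-2-ene
Product: 13 (4R)-5,5-dimethyl-2,4-bis(3-methylbut-2-en-1-yl)cyclohexan-1-one (both C2 epimers)
Conditions: LiN(i-Pr)2, THF, −78 °C; then 12, −78 → 0 °C
Reagents that add atoms: none
Why: Kinetic deprotonation should occur at the unhindered α-methylene (future C5) and not at the neopentyl α-methylene (future C1), and SN2 alkylation of the lithium enolate installs the second prenyl group; the epimers are not separated because this carbon becomes sp2 in step 6 and is set again in step 7.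

Step 6
Reactants: 13 (4R)-5,5-dimethyl-2,4-bis(3-methylbut-2-en-1-yl)cyclohexan-1-one
Product: 15 (5R)-2-methoxy-4,4-dimethyl-1,5-bis(3-methylbut-2-en-1-yl)cyclohex-1-ene (drawn as the C5=C9 isomer; used as the double-bond isomer mixture), via dimethyl ketal 14 (not isolated)
Conditions: HC(OMe)3, p-toluenesulfonic acid (cat.), MeOH, rt; then toluene, 110 °C (−MeOH)
Reagents that add atoms: trimethyl orthoformate, COC(OC)OC; methanol, CO
Why: Acid-catalysed ketalisation with the orthoformate as water scavenger and thermal loss of methanol should give the methyl enol ether; a mixture of double-bond isomers is acceptable because both should converge in step 7.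

Step 7
Reactants: 15 (5R)-2-methoxy-4,4-dimethyl-1,5-bis(3-methylbut-2-en-1-yl)cyclohex-1-ene; 16 malonyl dichloride; 17 3-methylbut-2-enal
Product: 20 tricyclic 2H-pyran (2,2-dimethyl-2H-pyran fused at C3–C4 of the 8,8-dimethyl-5,7-diprenylbicyclo[3.3.1]nonane-2,9-dione; ring oxygen on C4; C1–H; stereocentres as in 18), via bicyclic trione 18 (not isolated), via oxatriene 19 (not isolated)
Conditions: 16 (2 equiv), Et2O, −20 °C; then aq. KOH, benzyltriethylammonium chloride, rt; then AcOH to pH 6, 17, ethylenediammonium diacetate (cat.), MeOH, 50 °C; chromatography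
Reagents that add atoms: none
Why: Effenberger-type α,α′-annulation (close precedent on prenylated cyclohexanone methyl enol ethers) telescoped with a Knoevenagel/oxa-6π annulation (close precedent on cyclic 1,3-diones and enals): the tetrasubstituted enol-ether carbon C5 is C-acylated by malonyl dichloride, the oxocarbenium ion re-forms an enol ether towards C1, C1 attacks the tethered acyl chloride and the O-methyl group leaves as MeCl, after which hydroxide hydrolyses O-acylated material and trione 18 condenses at C3 with the enal to give oxatriene 19. The carbocycle C1–C2–C3–C4–C5–C9 closes by 6-(enolendo)-exo-trig C-acylation, and the pyran closes by 6π-electrocyclisation of the 1-oxatriene O4=C4–C3=CH–CH=CMe2. C5 is set by axial attack on the half-chair anti to the equatorial C7 prenyl group and C1 follows from the tether, because the three-carbon bridge can only span C1 and C5 in a cis-1,3-diaxial way; since C5 is sp2 in 15 and the enol-ether isomers interconvert under the HCl formed, the epimers of 13 and both double-bond isomers should funnel into the single trione 18. The step needs C- rather than O-acylation in the second bond formation, which is secured by the quaternary C5 (no aromatic pyranone can arise) and by the methyl cap on the C9 oxygen. It also needs the pyran oxygen on C4 and not on C2, so that C1–H stays flanked by the C2 and C9 carbonyl groups for step 10; both closures start from the same oxatriene and the substrate offers no strong bias between them, so 20 is separated by chromatography from its O2-closed isomer.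

Step 8
Reactants: 20 tricyclic 2H-pyran
Product: 21 tricyclic dihydropyran (20 with the pyran CH=CH reduced to CH2–CH2; stereocentres unchanged)
Conditions: H2 (1 atm), RhCl(PPh3)3 (5 mol %), benzene, rt
Reagents that add atoms: none
Why: Homogeneous hydrogenation with this rhodium complex discriminates strongly between di- and trisubstituted olefins, so the cis-disubstituted pyran olefin should be saturated while the two prenyl groups and the tetrasubstituted enol ether survive; no stereocentre is formed.

Step 9
Reactants: 22 (2R)-2-methylbutan-1-ol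
Product: 23 (2R)-2-methylbutanal
Conditions: 2,2,6,6-tetramethylpiperidin-1-oxyl (cat.), KBr (cat.), NaOCl, NaHCO3, CH2Cl2/H2O, 0 °C
Reagents that add atoms: none
Why: Nitroxyl-catalysed (Anelli) oxidation under buffered two-phase conditions should give the α-branched aldehyde without racemisation; it is used at once as a dried solution.

Step 10
Reactants: 21 tricyclic dihydropyran; 23 (2R)-2-methylbutanal
Product: 24 C1 carbinol (21 bearing a (2R)-1-hydroxy-2-methylbutyl group on C1; both carbinol epimers)
Conditions: LiN(i-Pr)2 (1.3 equiv), THF, −78 °C; then 23; then AcOH, −78 °C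
Reagents that add atoms: none
Why: The amide base removes the only acidic proton, the C1 bridgehead hydrogen flanked by the C2 and C9 carbonyl groups (C3 is blocked by the pyran ring), and the bridgehead lithium enolate should add to the aldehyde (aldol addition) with retention at C1, the cage allowing no other geometry; both carbinol epimers are oxidised in step 11.

Step 11
Reactants: 24 C1 carbinol
Product: 25 C1 ketone (21 bearing the (2R)-2-methylbutanoyl group on C1)
Conditions: Dess–Martin periodinane, NaHCO3, CH2Cl2, rt
Reagents that add atoms: none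
Why: Dess–Martin oxidation of the hindered secondary alcohol under buffered, non-basic conditions should give the ketone without touching the adjacent (R)-stereocentre, the prenyl groups or the vinylogous ester.

Step 12
Reactants: 25 C1 ketone
Product: 26 (1S,5S,7R)-4-hydroxy-3-(3-hydroxy-3-methylbutyl)-8,8-dimethyl-1-[(2R)-2-methylbutanoyl]-5,7-bis(3-methylbut-2-en-1-yl)bicyclo[3.3.1]non-3-ene-2,9-dione
Conditions: KOSiMe3, THF, rt → 40 °C; then dilute HCl to pH 4–5
Reagents that add atoms: potassium trimethylsilanolate, C[Si](C)(C)[O-].[K+]
Why: Addition–elimination of the silanolate at C4 of the vinylogous ester expels the tertiary alkoxide, which opens the temporary pyran ring and unmasks the tertiary alcohol and the vinylogous acid at once (vinylogous ester cleavage, driven by formation of the potassium enolate); the non-aqueous, near-ambient conditions are chosen to spare the stereocentre α to the acyl carbonyl, and no stereocentre is formed or broken.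

**Compound list**

1 | 2-methylbut-3-en-2-ol | CC(C)(O)C=C | starting material
2 | ethyl vinyl ether | C=COCC | starting material
3 | 3-(ethenyloxy)-3-methylbut-1-ene | C=COC(C)(C)C=C | intermediate
4 | 5-methylhex-4-enal | CC(C)=CCCC=O | intermediate
5 | but-3-en-2-one | CC(=O)C=C | starting material
6 | (2S)-2-(3-methylbut-2-en-1-yl)-5-oxohexanal | O=C[C@H](CC=C(C)C)CCC(C)=O | intermediate
7 | (4S)-4-(3-methylbut-2-en-1-yl)cyclohex-2-en-1-one | O=C1C=C[C@H](CC=C(C)C)CC1 | intermediate
8 | trimethyl{[(3S,4S)-3-methyl-4-(3-methylbut-2-en-1-yl)cyclohex-1-en-1-yl]oxy}silane (trans) | C[Si](C)(C)OC1=C[C@@H](C)[C@H](CC=C(C)C)CC1 | intermediate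
9 | (4S)-3-methyl-4-(3-methylbut-2-en-1-yl)cyclohex-2-en-1-one | O=C1C=C(C)[C@H](CC=C(C)C)CC1 | intermediate
10 | {[(4S)-3,3-dimethyl-4-(3-methylbut-2-en-1-yl)cyclohex-1-en-1-yl]oxy}trimethylsilane | C[Si](C)(C)OC1=CC(C)(C)[C@H](CC=C(C)C)CC1 | intermediate
11 | (4S)-3,3-dimethyl-4-(3-methylbut-2-en-1-yl)cyclohexan-1-one | O=C1CC(C)(C)[C@H](CC=C(C)C)CC1 | intermediate
12 | 1-bromo-3-methylbut-2-ene | CC(C)=CCBr | starting material
13 | (4R)-5,5-dimethyl-2,4-bis(3-methylbut-2-en-1-yl)cyclohexan-1-one (both C2 epimers) | O=C1CC(C)(C)[C@H](CC=C(C)C)CC1CC=C(C)C | intermediate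
14 | (4R)-1,1-dimethoxy-5,5-dimethyl-2,4-bis(3-methylbut-2-en-1-yl)cyclohexane | COC1(OC)CC(C)(C)[C@H](CC=C(C)C)CC1CC=C(C)C | intermediate
15 | (5R)-2-methoxy-4,4-dimethyl-1,5-bis(3-methylbut-2-en-1-yl)cyclohex-1-ene | COC1=C(CC=C(C)C)C[C@@H](CC=C(C)C)C(C)(C)C1 | intermediate
16 | malonyl dichloride | O=C(Cl)CC(=O)Cl | starting material
17 | 3-methylbut-2-enal | CC(C)=CC=O | starting material
18 | (1R,5S,7R)-8,8-dimethyl-5,7-bis(3-methylbut-2-en-1-yl)bicyclo[3.3.1]nonane-2,4,9-trione (core numbering of the target; C1–H; 7-prenyl exo) | O=C1CC(=O)[C@]2(CC=C(C)C)C[C@@H](CC=C(C)C)C(C)(C)[C@H]1C2=O | intermediate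
19 | oxatriene: 18 with a 3-methylbut-2-en-1-ylidene group on C3 (either geometry of the exocyclic double bond) | O=C1C(=CC=C(C)C)C(=O)[C@]2(CC=C(C)C)C[C@@H](CC=C(C)C)C(C)(C)[C@H]1C2=O | intermediate
20 | tricyclic 2H-pyran: 18 with C3 and the C4 oxygen joined by CH=CH–C(CH3)2 (ring oxygen on C4, C2 and C9 ketones) | O=C1C2=C(OC(C)(C)C=C2)[C@]3(CC=C(C)C)C[C@@H](CC=C(C)C)C(C)(C)[C@H]1C3=O | intermediate
21 | tricyclic dihydropyran: 20 with CH2–CH2 in place of CH=CH | O=C1C2=C(OC(C)(C)CC2)[C@]3(CC=C(C)C)C[C@@H](CC=C(C)C)C(C)(C)[C@H]1C3=O | intermediate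
22 | (2R)-2-methylbutan-1-ol | CC[C@@H](C)CO | starting material
23 | (2R)-2-methylbutanal | CC[C@@H](C)C=O | intermediate
24 | C1 carbinol: 21 with a (2R)-1-hydroxy-2-methylbutyl group on C1 (both carbinol epimers) | CC[C@@H](C)C(O)[C@]12C(=O)C3=C(OC(C)(C)CC3)[C@](CC=C(C)C)(C[C@@H](CC=C(C)C)C1(C)C)C2=O | intermediate
25 | C1 ketone: 21 with a (2R)-2-methylbutanoyl group on C1 | CC[C@@H](C)C(=O)[C@]12C(=O)C3=C(OC(C)(C)CC3)[C@](CC=C(C)C)(C[C@@H](CC=C(C)C)C1(C)C)C2=O | intermediate
26 | (1S,5S,7R)-4-hydroxy-3-(3-hydroxy-3-methylbutyl)-8,8-dimethyl-1-[(2R)-2-methylbutanoyl]-5,7-bis(3-methylbut-2-en-1-yl)bicyclo[3.3.1]non-3-ene-2,9-dione | CC[C@@H](C)C(=O)[C@]12C(=O)C(CCC(C)(C)O)=C(O)[C@](CC=C(C)C)(C[C@@H](CC=C(C)C)C1(C)C)C2=O | target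

**Step count**

Total: 12 steps. Longest linear sequence: 11 steps (steps 1–8 and 10–12; step 9 is a one-step side branch).

**Steps most likely to fail**

Step 7. What may go wrong: O-acylation of the enol oxygen (enol-lactone formation) may outrun the second C-acylation at the neopentyl carbon C1, the first acyl group may be lost by retro-Claisen cleavage during the hydroxide treatment, and closure of the pyran on the C2 oxygen may take a large share of the material. Fallback, from 15 back to 20: the two bonds are made one after the other, and the pyran is closed in between, when only one ketone oxygen can take part. C-Acylation of 15 with methyl 3-chloro-3-oxopropanoate (Et2O, −20 °C → rt) should give β-keto ester F1. Knoevenagel condensation of F1 with 17 (ethylenediammonium diacetate cat., MeOH, 50 °C) and oxa-6π closure on the ketone oxygen, the ester oxygen being no partner for the electrocyclisation, should give 2H-pyran ester F2 with the ring oxygen fixed on C4. LiN(i-Pr)2 (THF, −78 → −20 °C, AcOH quench at low temperature) should then form the C1–C2 bond by Dieckmann-type attack of the C9 ketone enolate, which can only form towards C1, on the ester, giving 20 as a single closure isomer.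

Step 8. What may go wrong: loss of chemoselectivity, that is partial saturation of the prenyl olefins, or stalling at the ring olefin next to the quaternary carbon. Fallback, from 18 back to 21: the saturated pyran is built directly, so no olefin has to be reduced. Step 7 is stopped after the hydroxide treatment and trione 18 is isolated by acidification. Treatment of 18 with paraformaldehyde and excess 2-methylpropene (ethylenediammonium diacetate cat., dioxane, sealed tube, 80 °C) should start a domino Knoevenagel/hetero-Diels–Alder reaction through 3-methylidene trione F3. The oxadiene O4=C4–C3=CH2 adds to the alkene with oxygen going to the tertiary carbon, giving 21 together with the O2-closed regioisomer F4, which is removed by chromatography. The route continues with 21 in step 10.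

Step 12. What may go wrong: base-mediated epimerisation at the carbon α to the C1 acyl carbonyl, retro-Claisen loss of the acyl group from the triacylated C1, or failure of the nucleophile to add to the hindered C4. Fallback, from 21 back to 26: the pyran is opened before any acyl group is present, and the end game uses a methyl ether that is removed by chloride. LiOH (dioxane/H2O, 90 °C) should open 21 to hydroxy trione F5. O-Methylation (Me3SiCHN2, MeOH/toluene) should give the C4 methyl ether F6, which has the C2 carbonyl next to C1–H, and the C2 methyl ether F7, which is hydrolysed back to F5. Treatment of F6 with LiN(i-Pr)2 (2.2 equiv, the tertiary alcohol carried as its alkoxide) and 23 should give carbinol F8, and Dess–Martin oxidation should give O-methyl ketone F9. LiCl in DMSO at 120 °C then removes the methyl group by SN2 attack of chloride at carbon, so that no oxygen nucleophile or strong base meets the acylated compound, and should give 26.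

Further compounds
F1 | step 7 | methyl 3-[(1R,5R)-4,4-dimethyl-1,5-bis(3-methylbut-2-en-1-yl)-2-oxocyclohexyl]-3-oxopropanoate (acyl group trans to the 5-prenyl group) | COC(=O)CC(=O)[C@]1(CC=C(C)C)C[C@@H](CC=C(C)C)C(C)(C)CC1=O
F2 | step 7 | methyl 6-[(1S,5R)-4,4-dimethyl-1,5-bis(3-methylbut-2-en-1-yl)-2-oxocyclohexyl]-2,2-dimethyl-2H-pyran-5-carboxylate (ring stereocentres placed as in F1) | COC(=O)C1=C(OC(C)(C)C=C1)[C@]2(CC=C(C)C)C[C@@H](CC=C(C)C)C(C)(C)CC2=O
F3 | step 8 | 3-methylidene derivative of trione 18 | C=C1C(=O)[C@]2(CC=C(C)C)C[C@@H](CC=C(C)C)C(C)(C)[C@H](C1=O)C2=O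
F4 | step 8 | regioisomer of 21 with the ring oxygen on C2 | O=C1C2=C(OC(C)(C)CC2)[C@H]3C(C)(C)[C@H](CC=C(C)C)C[C@]1(CC=C(C)C)C3=O
F5 | step 12 | 3-(3-hydroxy-3-methylbutyl) derivative of trione 18 (enol form) | O=C1C(CCC(C)(C)O)=C(O)[C@]2(CC=C(C)C)C[C@@H](CC=C(C)C)C(C)(C)[C@H]1C2=O
F6 | step 12 | C4 methyl ether of F5 | O=C1C(CCC(C)(C)O)=C(OC)[C@]2(CC=C(C)C)C[C@@H](CC=C(C)C)C(C)(C)[C@H]1C2=O
F7 | step 12 | C2 methyl ether of F5 | O=C1C(CCC(C)(C)O)=C(OC)[C@H]2C(C)(C)[C@H](CC=C(C)C)C[C@]1(CC=C(C)C)C2=O
F8 | step 12 | C1 carbinol of F6 ((2R)-1-hydroxy-2-methylbutyl group on C1; both carbinol epimers) | CC[C@@H](C)C(O)[C@]12C(=O)C(CCC(C)(C)O)=C(OC)[C@](CC=C(C)C)(C[C@@H](CC=C(C)C)C1(C)C)C2=O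
F9 | step 12 | C4 methyl ether of 26 | CC[C@@H](C)C(=O)[C@]12C(=O)C(CCC(C)(C)O)=C(OC)[C@](CC=C(C)C)(C[C@@H](CC=C(C)C)C1(C)C)C2=O
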